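**Plan**
- Retrosynthesis: the O-1–C-2 ketal bond and six benzyl ethers are cut first, then the C-2–C-3 bond, then the O-7''–C-2 ether bond. The C-3–C-8'' and C-4–C-4a bonds follow (two aryllithium acylations of an oxalic bis-Weinreb amide). The flavan is cut last, at its C-2''–aryl bond and C-4'' oxygen, back to a chromone.
- Forward: the flavan pyran ring comes from the chromone. A 1,2-diketone then links the two phloroglucinol rings. The dihydrofuran ring closes by C-2–C-3 bond formation, and the pyranone ring closes last by ketalisation.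
- Enabling feature: C-3 is a tertiary carbinol next to the C-4 ketone and sits on C-8'', ortho to O-7'', the oxygen that carries C-2. C-2 is at aroyl oxidation level. A masked aroyl anion hung on O-7'' therefore reaches the diketone carbon C-3 through a five-membered transition state that becomes the dihydrofuran ring.
- Stereochemistry: C-2'' comes from a ligand-controlled rhodium conjugate arylation. C-3 is created in the key step without useful bias from the remote C-2''; its two epimers are diastereomers and are separated. C-2 follows from the obligatory cis fusion of the five/six ketal.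

Key step: step 12

Remark: flavonoid locants are used (C-2, C-3, C-4 and ring A for the flavonol-derived half, double-primed locants for the flavan half); compounds 1, 3, 9, 11 and 17 are taken as commercial.

Step 1
Reactants: 1 5,7-dihydroxy-4H-chromen-4-one
Product: 2 5-hydroxy-7-(methoxymethoxy)-4H-chromen-4-one
Conditions: MOMCl (1.05 equiv), N,N-diisopropylethylamine, CH2Cl2, 0 °C to rt
Reagents that add atoms: chloromethyl methyl ether, COCCl
Why: Williamson-type O-alkylation; the 7-hydroxyl, para to the pyranone carbonyl, is far more acidic and nucleophilic than the 5-hydroxyl, which is hydrogen-bonded to C-4=O, so one equivalent should protect O-7 only.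

Step 2
Reactants: 2 5-hydroxy-7-(methoxymethoxy)-4H-chromen-4-one; 3 [4-(benzyloxy)phenyl]boronic acid
Product: 4 (2S)-2-[4-(benzyloxy)phenyl]-5-hydroxy-7-(methoxymethoxy)chroman-4-one
Conditions: [Rh(OH)(cod)]2 (cat.), (S)-MeO-F12-BIPHEP (cat.), CH2Cl2/H2O, rt
Reagents that add atoms: none
Why: Hayashi–Miyaura rhodium-catalysed asymmetric 1,4-addition of the arylboronic acid to the chromone C-2=C-3 bond; the ligand controls the face of C-2, and its S hand is expected from the usual quadrant model for biaryl bisphosphine rhodium aryl species to give the 2S flavanone (to be confirmed by correlation on the first run).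

Step 3
Reactants: 4 (2S)-2-[4-(benzyloxy)phenyl]-5-hydroxy-7-(methoxymethoxy)chroman-4-one
Product: 6 (2S)-2-[4-(benzyloxy)phenyl]-7-(methoxymethoxy)chroman-5-ol, via aryl ethyl carbonate 5 (not isolated)
Conditions: ClCO2Et, Et3N, THF, 0 °C; filter; then NaBH4, THF/H2O, 0 °C to rt
Reagents that add atoms: none
Why: reductive deoxygenation of an ortho-hydroxyaryl ketone through its ethyl carbonate; borohydride reduces C-4=O, the carbonate migrates to the new alkoxide and is expelled by the 5-phenoxide to give an ortho-quinone methide that takes a second hydride at C-4, so C-4 becomes CH2 and the 5-hydroxyl returns while C-2 is untouched.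

Step 4
Reactants: 6 (2S)-2-[4-(benzyloxy)phenyl]-7-(methoxymethoxy)chroman-5-ol
Product: 7 (2S)-5-(benzyloxy)-2-[4-(benzyloxy)phenyl]-7-(methoxymethoxy)chroman
Conditions: BnBr, K2CO3, DMF, rt
Reagents that add atoms: benzyl bromide, BrCc1ccccc1
Why: Williamson ether synthesis on the only free phenol; with no carbonyl left the flavan cannot racemise by base-induced ring opening.

Step 5
Reactants: 7 (2S)-5-(benzyloxy)-2-[4-(benzyloxy)phenyl]-7-(methoxymethoxy)chroman
Product: 8 (2S)-5-(benzyloxy)-2-[4-(benzyloxy)phenyl]-8-bromo-7-(methoxymethoxy)chroman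
Conditions: NBS (1.0 equiv), CH2Cl2, −78 °C to 0 °C
Reagents that add atoms: N-bromosuccinimide, O=C1CCC(=O)N1Br
Why: electrophilic aromatic bromination of the phloroglucinol-type ring, far more electron-rich than the monoalkoxy ring; C-8 (between the ring oxygen and the MOM ether) is less hindered than C-6 (between two freely rotating ethers), the selectivity known for benzylated flavan-3-ols.

Step 6
Reactants: 9 1,3,5-tris(benzyloxy)benzene
Product: 10 1,3,5-tris(benzyloxy)-2-bromobenzene
Conditions: NBS (1.0 equiv), CH2Cl2, 0 °C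
Reagents that add atoms: N-bromosuccinimide, O=C1CCC(=O)N1Br
Why: electrophilic aromatic bromination; the three free positions are equivalent, so monobromination with one equivalent is unambiguous.

Step 7
Reactants: 10 1,3,5-tris(benzyloxy)-2-bromobenzene; 11 N,N'-dimethoxy-N,N'-dimethyloxamide
Product: 13 N-methoxy-N-methyl-2-oxo-2-[2,4,6-tris(benzyloxy)phenyl]acetamide, via aryllithium 12 (not isolated)
Conditions: n-BuLi, THF, −78 °C; cannulate into 11 (1.5 equiv), THF, −78 °C; NH4Cl (aq)
Reagents that add atoms: none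
Why: bromine–lithium exchange followed by Weinreb ketone synthesis on one end of the oxalic bis-amide; the chelated tetrahedral adduct survives until quench and inverse addition to excess 11 suppresses double arylation.

Step 8
Reactants: 8 (2S)-5-(benzyloxy)-2-[4-(benzyloxy)phenyl]-8-bromo-7-(methoxymethoxy)chroman; 13 N-methoxy-N-methyl-2-oxo-2-[2,4,6-tris(benzyloxy)phenyl]acetamide
Product: 15 1-[(2S)-5-(benzyloxy)-2-[4-(benzyloxy)phenyl]-7-(methoxymethoxy)chroman-8-yl]-2-[2,4,6-tris(benzyloxy)phenyl]ethane-1,2-dione, via 8-lithioflavan 14 (not isolated)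
Conditions: n-BuLi, THF, −78 °C; then 13, −78 °C to −40 °C; NH4Cl (aq)
Reagents that add atoms: none
Why: bromine–lithium exchange and Weinreb ketone synthesis; the amide carbonyl of 13 is the accessible electrophile because the neighbouring ketone is shielded by two ortho benzyloxy groups and deactivated by the trialkoxyphenyl ring, and the chelated adduct releases the 1,2-diketone only on work-up.

Step 9
Reactants: 15 1-[(2S)-5-(benzyloxy)-2-[4-(benzyloxy)phenyl]-7-(methoxymethoxy)chroman-8-yl]-2-[2,4,6-tris(benzyloxy)phenyl]ethane-1,2-dione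
Product: 16 1-[(2S)-5-(benzyloxy)-2-[4-(benzyloxy)phenyl]-7-hydroxychroman-8-yl]-2-[2,4,6-tris(benzyloxy)phenyl]ethane-1,2-dione
Conditions: 2 M HCl, MeOH/THF, 40 °C
Reagents that add atoms: none
Why: acid hydrolysis of the aryl MOM acetal, assisted by the ortho carbonyl; benzyl ethers, the diketone and the flavan ether (a poorly basic, acyl-flanked aryl ether oxygen) are stable to dilute acid.

Step 10
Reactants: 17 4-(benzyloxy)benzaldehyde
Product: 18 1-{[4-(benzyloxy)phenyl](chloro)methyl}-1H-benzotriazole (racemic)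
Conditions: 1H-benzotriazole, SOCl2, toluene, rt to 60 °C; used crude
Reagents that add atoms: 1H-benzotriazole, c1ccc2[nH]nnc2c1; thionyl chloride, ClS(Cl)=O
Why: benzotriazole–aldehyde condensation to the hemiaminal and its chlorination (a Mannich-type N,Cl-acetal synthesis) gives a reactive alpha-chloroalkyl benzotriazole that is used directly because it hydrolyses easily.

Step 11
Reactants: 16 1-[(2S)-5-(benzyloxy)-2-[4-(benzyloxy)phenyl]-7-hydroxychroman-8-yl]-2-[2,4,6-tris(benzyloxy)phenyl]ethane-1,2-dione; 18 1-{[4-(benzyloxy)phenyl](chloro)methyl}-1H-benzotriazole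
Product: 19 1-[(2S)-7-{(1H-benzotriazol-1-yl)[4-(benzyloxy)phenyl]methoxy}-5-(benzyloxy)-2-[4-(benzyloxy)phenyl]chroman-8-yl]-2-[2,4,6-tris(benzyloxy)phenyl]ethane-1,2-dione (both epimers at the acetal carbon)
Conditions: NaH, THF, 0 °C; then 18, 0 °C to rt
Reagents that add atoms: none
Why: SN1-like Williamson O-alkylation; the chloride ionises to a benzotriazole- and aryl-stabilised cation that the sodium phenoxide of 16 captures, low temperature and short time are meant to outrun benzilic-type rearrangement of the phenoxide onto the diketone, and the epimeric acetal carbon is of no consequence because it is deprotonated next.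

Step 12
Reactants: 19 1-[(2S)-7-{(1H-benzotriazol-1-yl)[4-(benzyloxy)phenyl]methoxy}-5-(benzyloxy)-2-[4-(benzyloxy)phenyl]chroman-8-yl]-2-[2,4,6-tris(benzyloxy)phenyl]ethane-1,2-dione
Product: 21 (3R)-2-methoxy-2-[4-(benzyloxy)phenyl]-3-hydroxy-3-[2,4,6-tris(benzyloxy)benzoyl]-2,3-dihydrofuran fused through O-7''/C-8'' to (2''S)-5''-(benzyloxy)-2''-[4-(benzyloxy)phenyl]chroman (both C-2 anomers), via benzotriazolyl aldol potassium alkoxide 20 (not isolated)
Conditions: KN(SiMe3)2 (1.3 equiv), THF, −78 °C; then MeSO3H (3 equiv), MeOH, −78 °C to rt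
Reagents that add atoms: methanol, CO
Why: The silylamide removes the acetal proton of 19 (acidified by benzotriazole, the aryl ring and the aryloxy oxygen) and the resulting masked 4-(benzyloxy)benzoyl anion, held on O-7'', adds to the neighbouring diketone carbonyl C-3 to form the C-2–C-3 bond and the dihydrofuran ring; acidic methanol then protonates the C-3 alkoxide and exchanges benzotriazole for methoxide through the C-2 oxocarbenium ion, so C-2 leaves the step at ketal oxidation level. The closest known reaction type is the addition of metalated 1-(alpha-alkoxybenzyl)benzotriazoles, established acyl anion equivalents, to ketones followed by acid solvolysis of the benzotriazole, run here as an intramolecular aldol-type addition. The ring closes in the 5-exo-trig mode. C-3 is the only lasting new stereocentre: C-2'' is too remote to bias the two faces of the twisted C-3 carbonyl, so both C-3 epimers are expected and, being diastereomers because C-2'' is fixed, they are separated by chromatography at the stage of 21 (the 3R series is carried on), while C-2 arises as an anomeric mixture that the last step resets. The step needs deprotonation to outrun attack of the base on the diketone, which the bulky non-nucleophilic silylamide and the absence of enolisable hydrogens should secure (the fast cyclisation drains the deprotonation equilibrium), and it needs closure onto C-3 in preference to 6-exo closure onto C-4, which the smaller ring and the two ortho benzyloxy groups shielding C-4 should secure.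

Step 13
Reactants: 21 (3R)-2-methoxy-2-[4-(benzyloxy)phenyl]-3-hydroxy-3-[2,4,6-tris(benzyloxy)benzoyl]-2,3-dihydrofuran fused through O-7''/C-8'' to (2''S)-5''-(benzyloxy)-2''-[4-(benzyloxy)phenyl]chroman
Product: 23 CNP0208300.2 (2R,3R,2''S), via hexaphenol methyl ketal 22 (not isolated)
Conditions: H2 (1 atm), Pd(OH)2/C, THF/MeOH, rt; filter; then HCl (cat.), MeOH, rt
Reagents that add atoms: none
Why: hydrogenolysis of the six benzyl ethers followed by acid-catalysed intramolecular transketalisation, in which the C-2 oxocarbenium ion is captured by either of the two equivalent ortho hydroxyls of ring A (6-exo closure of the pyranone ring); the five/six ring-fused ketal can only be cis so C-2 is set by C-3, and the aryl ketone and tertiary benzylic C–O bonds are expected to survive as they do in debenzylations of flavans and doubly linked proanthocyanidins.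

**Compound list**
1 | 5,7-dihydroxy-4H-chromen-4-one | O=c1ccoc2cc(O)cc(O)c12 | starting material
2 | 5-hydroxy-7-(methoxymethoxy)-4H-chromen-4-one | O=c1ccoc2cc(OCOC)cc(O)c12 | intermediate
3 | [4-(benzyloxy)phenyl]boronic acid | OB(O)c1ccc(OCc2ccccc2)cc1 | starting material
4 | (2S)-2-[4-(benzyloxy)phenyl]-5-hydroxy-7-(methoxymethoxy)chroman-4-one | O=C1C[C@@H](c2ccc(OCc3ccccc3)cc2)Oc2cc(OCOC)cc(O)c12 | intermediate
5 | (2S)-2-[4-(benzyloxy)phenyl]-7-(methoxymethoxy)-4-oxochroman-5-yl ethyl carbonate | CCOC(=O)Oc1cc(OCOC)cc2O[C@H](c3ccc(OCc4ccccc4)cc3)CC(=O)c12 | intermediate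
6 | (2S)-2-[4-(benzyloxy)phenyl]-7-(methoxymethoxy)chroman-5-ol | Oc1cc(OCOC)cc2O[C@H](c3ccc(OCc4ccccc4)cc3)CCc12 | intermediate
7 | (2S)-5-(benzyloxy)-2-[4-(benzyloxy)phenyl]-7-(methoxymethoxy)chroman | COCOc1cc2O[C@H](c3ccc(OCc4ccccc4)cc3)CCc2c(OCc2ccccc2)c1 | intermediate
8 | (2S)-5-(benzyloxy)-2-[4-(benzyloxy)phenyl]-8-bromo-7-(methoxymethoxy)chroman | COCOc1c(Br)c2O[C@H](c3ccc(OCc4ccccc4)cc3)CCc2c(OCc2ccccc2)c1 | intermediate
9 | 1,3,5-tris(benzyloxy)benzene | c1ccc(COc2cc(OCc3ccccc3)cc(OCc3ccccc3)c2)cc1 | starting material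
10 | 1,3,5-tris(benzyloxy)-2-bromobenzene | Brc1c(OCc2ccccc2)cc(OCc2ccccc2)cc1OCc1ccccc1 | intermediate
11 | N,N'-dimethoxy-N,N'-dimethyloxamide | CON(C)C(=O)C(=O)N(C)OC | starting material
12 | [2,4,6-tris(benzyloxy)phenyl]lithium | [Li]c1c(OCc2ccccc2)cc(OCc2ccccc2)cc1OCc1ccccc1 | intermediate
13 | N-methoxy-N-methyl-2-oxo-2-[2,4,6-tris(benzyloxy)phenyl]acetamide | CON(C)C(=O)C(=O)c1c(OCc2ccccc2)cc(OCc2ccccc2)cc1OCc1ccccc1 | intermediate
14 | [(2S)-5-(benzyloxy)-2-[4-(benzyloxy)phenyl]-7-(methoxymethoxy)chroman-8-yl]lithium | COCOc1c([Li])c2O[C@H](c3ccc(OCc4ccccc4)cc3)CCc2c(OCc2ccccc2)c1 | intermediate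
15 | 1-[(2S)-5-(benzyloxy)-2-[4-(benzyloxy)phenyl]-7-(methoxymethoxy)chroman-8-yl]-2-[2,4,6-tris(benzyloxy)phenyl]ethane-1,2-dione | COCOc1c(C(=O)C(=O)c2c(OCc3ccccc3)cc(OCc3ccccc3)cc2OCc2ccccc2)c2O[C@H](c3ccc(OCc4ccccc4)cc3)CCc2c(OCc2ccccc2)c1 | intermediate
16 | 1-[(2S)-5-(benzyloxy)-2-[4-(benzyloxy)phenyl]-7-hydroxychroman-8-yl]-2-[2,4,6-tris(benzyloxy)phenyl]ethane-1,2-dione | Oc1c(C(=O)C(=O)c2c(OCc3ccccc3)cc(OCc3ccccc3)cc2OCc2ccccc2)c2O[C@H](c3ccc(OCc4ccccc4)cc3)CCc2c(OCc2ccccc2)c1 | intermediate
17 | 4-(benzyloxy)benzaldehyde | O=Cc1ccc(OCc2ccccc2)cc1 | starting material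
18 | 1-{[4-(benzyloxy)phenyl](chloro)methyl}-1H-benzotriazole (racemic) | ClC(c1ccc(OCc2ccccc2)cc1)n1nnc2ccccc12 | intermediate
19 | 1-[(2S)-7-{(1H-benzotriazol-1-yl)[4-(benzyloxy)phenyl]methoxy}-5-(benzyloxy)-2-[4-(benzyloxy)phenyl]chroman-8-yl]-2-[2,4,6-tris(benzyloxy)phenyl]ethane-1,2-dione (acetal carbon as both epimers) | c1ccc2c(c1)nnn2C(c1ccc(OCc2ccccc2)cc1)Oc1c(C(=O)C(=O)c2c(OCc3ccccc3)cc(OCc3ccccc3)cc2OCc2ccccc2)c2O[C@H](c3ccc(OCc4ccccc4)cc3)CCc2c(OCc2ccccc2)c1 | intermediate
20 | potassium 3-olate of the aldol adduct: 2-(1H-benzotriazol-1-yl)-2-[4-(benzyloxy)phenyl]-3-[2,4,6-tris(benzyloxy)benzoyl]-2,3-dihydrofuran fused through O-7''/C-8'' to the (2''S)-flavan of 19; C-3 arranged as in 21 (descriptor 3S here because nitrogen replaces oxygen at C-2), C-2 as both epimers | [K+].c1ccc2c(c1)nnn2C1(c2ccc(OCc3ccccc3)cc2)Oc2cc(OCc3ccccc3)c3CC[C@@H](c4ccc(OCc5ccccc5)cc4)Oc3c2[C@@]1([O-])C(=O)c1c(OCc2ccccc2)cc(OCc2ccccc2)cc1OCc1ccccc1 | intermediate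
21 | (3R)-2-methoxy-2-[4-(benzyloxy)phenyl]-3-hydroxy-3-[2,4,6-tris(benzyloxy)benzoyl]-2,3-dihydrofuran fused through O-7''/C-8'' to (2''S)-5''-(benzyloxy)-2''-[4-(benzyloxy)phenyl]chroman (both C-2 anomers) | COC1(c2ccc(OCc3ccccc3)cc2)Oc2cc(OCc3ccccc3)c3CC[C@@H](c4ccc(OCc5ccccc5)cc4)Oc3c2[C@@]1(O)C(=O)c1c(OCc2ccccc2)cc(OCc2ccccc2)cc1OCc1ccccc1 | intermediate
22 | hexaphenol of 21: (3R)-2-methoxy-2-(4-hydroxyphenyl)-3-hydroxy-3-(2,4,6-trihydroxybenzoyl)-2,3-dihydrofuran fused through O-7''/C-8'' to (2''S)-5''-hydroxy-2''-(4-hydroxyphenyl)chroman | COC1(c2ccc(O)cc2)Oc2cc(O)c3CC[C@@H](c4ccc(O)cc4)Oc3c2[C@@]1(O)C(=O)c1c(O)cc(O)cc1O | intermediate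
23 | CNP0208300.2: (2R,3R)-3,5,7-trihydroxy-2-(4-hydroxyphenyl)chroman-4-one whose C-2 is bonded to O-7'' and whose C-3 is bonded to C-8'' of (2''S)-5''-hydroxy-2''-(4-hydroxyphenyl)chroman (cis-fused benzofuro[2,3-b]chromenone ketal) | O=C1c2c(O)cc(O)cc2O[C@@]2(c3ccc(O)cc3)Oc3cc(O)c4c(c3[C@@]12O)O[C@H](c1ccc(O)cc1)CC4 | target

Total step count: 13. Longest linear sequence: 10 steps (steps 1, 2, 3, 4, 5, 8, 9, 11, 12, 13).

**Steps most likely to fail**

Step 12. The silylamide may transfer an electron to the 1,2-diketone, or add to it, before it removes the acetal proton. Facial discrimination at the C-3 carbonyl is also expected to be poor, which costs about half the material as the C-3 epimer. The fallback keeps the tethered-anion idea but changes the activating group to an ester that is later excised by oxidative decarboxylation; it sets out from 16 and returns to the route at 21. Commercial 4-(benzyloxy)phenylacetic acid is O-allylated (allyl bromide, K2CO3, DMF) to allyl [4-(benzyloxy)phenyl]acetate F1. Bromination of its lithium enolate (LiN(SiMe3)2, then CBr4, THF, −78 °C) gives allyl bromo[4-(benzyloxy)phenyl]acetate F2. Phenol 16 and F2 with K2CO3 in DMF at rt should undergo O-alkylation and, in the same flask, aldol closure of the ester enolate onto C-3 (an interrupted Rap–Stoermer benzofuran synthesis, which stops at the aldol stage because C-2 is quaternary). This gives the allyl 3-hydroxy-2,3-dihydrobenzofuran-2-carboxylate F3. Pd(PPh3)4 and morpholine in THF free the carboxylic acid F4 without base, which avoids retro-aldol cleavage. Anodic decarboxylation in methanol (Hofer–Moest reaction, carbon anode, catalytic NaOCH3) replaces the carboxyl group at C-2 by methoxide and delivers 21. The C-3 epimers are separated there as in the main route.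

Step 8. The hindered aryllithium 14 may attack the ketone carbonyl of 13, or be consumed by proton or electron transfer, instead of adding to the amide carbonyl. The fallback makes the aryl–carbon bond by palladium catalysis and raises the oxidation level afterwards; it sets out from 8 and returns at 15. Commercial 2',4',6'-trihydroxyacetophenone is perbenzylated (BnBr, K2CO3, DMF, 80 °C) to 1-[2,4,6-tris(benzyloxy)phenyl]ethanone F5. Palladium-catalysed ketone alpha-arylation of F5 with bromide 8 (Pd(OAc)2, XPhos, NaOC(CH3)3, toluene, 80 °C) gives the deoxybenzoin 2-[(2S)-5-(benzyloxy)-2-[4-(benzyloxy)phenyl]-7-(methoxymethoxy)chroman-8-yl]-1-[2,4,6-tris(benzyloxy)phenyl]ethanone F6. Riley oxidation of its doubly activated methylene (SeO2, dioxane/H2O, 90 °C) gives diketone 15.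

Step 13. Hydrogenolysis may continue into the benzylic C–O bonds at the ketal carbon C-2 or at C-2'', or stall through catalyst poisoning before all six benzyl groups are gone. The fallback replaces hydrogen by a Lewis acid; it sets out from 21 and arrives directly at 23. BCl3 with pentamethylbenzene as benzyl-cation scavenger (CH2Cl2, −78 °C to −20 °C) cleaves the aryl benzyl ethers. The same Lewis acid ionises the methyl ketal, so ketal closure by the ring A hydroxyl follows on warming and aqueous work-up. This adds no further compound (none F0).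

Further compounds
F1 | step 12 | allyl [4-(benzyloxy)phenyl]acetate | C=CCOC(=O)Cc1ccc(OCc2ccccc2)cc1
F2 | step 12 | allyl bromo[4-(benzyloxy)phenyl]acetate (racemic) | C=CCOC(=O)C(Br)c1ccc(OCc2ccccc2)cc1
F3 | step 12 | allyl 2-[4-(benzyloxy)phenyl]-3-hydroxy-3-[2,4,6-tris(benzyloxy)benzoyl]-2,3-dihydrofuran-2-carboxylate fused through O-7''/C-8'' to (2''S)-5''-(benzyloxy)-2''-[4-(benzyloxy)phenyl]chroman (C-3 arranged as in 21, C-2 as both epimers) | C=CCOC(=O)C1(c2ccc(OCc3ccccc3)cc2)Oc2cc(OCc3ccccc3)c3CC[C@@H](c4ccc(OCc5ccccc5)cc4)Oc3c2[C@@]1(O)C(=O)c1c(OCc2ccccc2)cc(OCc2ccccc2)cc1OCc1ccccc1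
F4 | step 12 | carboxylic acid of F3 | OC(=O)C1(c2ccc(OCc3ccccc3)cc2)Oc2cc(OCc3ccccc3)c3CC[C@@H](c4ccc(OCc5ccccc5)cc4)Oc3c2[C@@]1(O)C(=O)c1c(OCc2ccccc2)cc(OCc2ccccc2)cc1OCc1ccccc1
F5 | step 8 | 1-[2,4,6-tris(benzyloxy)phenyl]ethanone | CC(=O)c1c(OCc2ccccc2)cc(OCc2ccccc2)cc1OCc1ccccc1
F6 | step 8 | 2-[(2S)-5-(benzyloxy)-2-[4-(benzyloxy)phenyl]-7-(methoxymethoxy)chroman-8-yl]-1-[2,4,6-tris(benzyloxy)phenyl]ethanone | O=C(Cc1c(OCOC)cc(OCc2ccccc2)c2CC[C@@H](c3ccc(OCc4ccccc4)cc3)Oc12)c1c(OCc2ccccc2)cc(OCc2ccccc2)cc1OCc1ccccc1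
F0 | step 13 | none | none
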